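**Retrosynthetic overview**
1. The target (14-O-acetylandrographolide) is opened at C12=C13: aldol addition and E1cB elimination join decalin aldehyde 22 to the silyl ether 24 of (S)-β-hydroxy-γ-butyrolactone. The C14 acetate goes on last, with the 3,19-diol held as an acetonide.
2. The 3,19-diol and C18 come from a C3 ketone/C19 ester (β-keto ester methylation, then LiAlH4). A temporary C1 ketone is removed before that by Stork–Danheiser transposition and conjugate reduction.
3. Key disconnection: both rings of the decalin are made in one pot from the acyclic keto alkylidenemalonate 11. Ring B closes first (C10 enolate to C5, Michael), ring A second (C2 enolate to the C3 ester carbon, Claisen).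
4. Feature that makes this possible: across ring A the unit C10–C1–C2 (C1 a temporary ketone whose two α-carbons are C10 and C2) faces the unit C5–C4–C3 (C4 carrying C3 and C19 as a malonate). C5 is thereby a Michael acceptor and C3 an acylating carbon; the C3 oxygen of the target is a malonate carbonyl oxygen.
5. 11 is built on 5,6-dihydro-2H-pyran-2-one (C1, C9–C12): rhodium-catalysed asymmetric conjugate alkenylation sets C9 and brings C5–C8 and C17, MeI brings C20, MeLi brings C2, dimethyl malonate brings C3, C4 and C19.

Key step: step 9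

Remark: labdane numbering of the target is used for all intermediates (ring A = C1–C5, C10; ring B = C5–C10; C11–C12 side chain; C17 exocyclic methylene; C18 and C19 on C4; C20 on C10; C13–C16 lactone).
Remark: 5,5-dimethoxypentan-2-one (levulinaldehyde dimethyl acetal) is assumed to be a catalogue compound.

**Step 1**
Reactants: 1 5,5-dimethoxypentan-2-one
Product: 2 5,5-dimethoxypent-1-en-2-yl triflate
Conditions: LDA (LiN(iPr)2, 1.05 equiv), THF, −78 °C; PhNTf2, −78 → 0 °C
Reagents that add atoms: N-phenylbis(trifluoromethanesulfonimide), O=S(=O)(N(c1ccccc1)S(=O)(=O)C(F)(F)F)C(F)(F)F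
Why: Kinetic deprotonation of the methyl ketone at the methyl group and O-triflation of the enolate (enol triflate synthesis) should give the terminal enol triflate.

**Step 2**
Reactants: 2 5,5-dimethoxypent-1-en-2-yl triflate
Product: 3 alkenyl pinacol boronate
Conditions: B2pin2, PdCl2(PPh3)2 (3 mol%), PPh3 (6 mol%), KOPh (1.5 equiv), toluene, 50 °C
Reagents that add atoms: bis(pinacolato)diboron, CC1(C)OB(OC1(C)C)B1OC(C)(C)C(C)(C)O1
Why: Miyaura borylation of an alkenyl triflate should give the 1,1-disubstituted alkenylboronate and leave the acetal untouched.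

**Step 3**
Reactants: 3 alkenyl pinacol boronate; 4 5,6-dihydro-2H-pyran-2-one
Product: 5 (4S)-4-alkenyl δ-lactone
Conditions: [RhCl(C8H12)]2 (2.5 mol%; C8H12 = 1,5-cyclooctadiene), (S)-BINAP (6 mol%), KOH (0.5 equiv), dioxane/H2O 10:1, 40 °C
Reagents that add atoms: none
Why: Hayashi–Miyaura rhodium-catalysed asymmetric 1,4-addition of the alkenylboron reagent to the unsaturated lactone should set the future C9 as (S)-5, the BINAP–rhodium alkenyl species adding to one enantioface in the sense established for this ligand with six-membered cyclic acceptors.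

**Step 4**
Reactants: 5 (4S)-4-alkenyl δ-lactone
Product: 6 trans-3-methyl-4-alkenyl δ-lactone
Conditions: LDA (1.1 equiv), THF, −78 °C; MeI, −78 → −20 °C
Reagents that add atoms: iodomethane, CI
Why: Lactone enolate alkylation should put the methyl group (C20) trans to the C4 substituent; this centre (future C10) becomes an enolate again in step 9, so its configuration does not matter.

**Step 5**
Reactants: 6 trans-3-methyl-4-alkenyl δ-lactone
Product: 7 hydroxy methyl ketone
Conditions: MeLi (1.05 equiv), THF, −78 °C; then H2O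
Reagents that add atoms: methyllithium, [Li]C
Why: Addition of one equivalent of MeLi to a δ-lactone at low temperature stops at the lithium lactolate, which on work-up should give the methyl ketone (C1=O, C2) and the free C12 hydroxyl.

**Step 6**
Reactants: 7 hydroxy methyl ketone
Product: 8 TIPS ether keto acetal
Conditions: TIPSCl, imidazole, DMF, 23 °C
Reagents that add atoms: triisopropylsilyl chloride, CC(C)[Si](Cl)(C(C)C)C(C)C
Why: Silylation of the primary alcohol; the TIPS ether is chosen to survive aqueous acid, methoxide, hydride and methylation conditions up to step 16.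

**Step 7**
Reactants: 8 TIPS ether keto acetal
Product: 9 keto aldehyde
Conditions: 1 M aq. oxalic acid, THF, 23 °C
Reagents that add atoms: water, O
Why: Mild acid hydrolysis of the dimethyl acetal should free the C5 aldehyde without touching the TIPS ether or the 1,1-disubstituted alkene.

**Step 8**
Reactants: 9 keto aldehyde; 10 dimethyl malonate
Product: 11 keto alkylidenemalonate
Conditions: piperidine (10 mol%), AcOH (10 mol%), benzene, 4 Å molecular sieves, 23 °C
Reagents that add atoms: none
Why: Knoevenagel condensation is selective for the aldehyde over the hindered methyl ketone and should give the alkylidene malonate (C5=C4).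

**Step 9**
Reactants: 11 keto alkylidenemalonate
Product: 13 trans-decalin-1,3-dione 4-ester, via Michael adduct 12 (not isolated)
Conditions: NaOMe (3 equiv), MeOH, 0.02 M, 65 °C; then 1 M HCl
Reagents that add atoms: none
Why: Methoxide equilibrates the ketone enolates of 11; only the C10 enolate reaches C5 through a six-membered transition state, and its Michael addition to the alkylidene malonate (6-exo-trig) closes ring B, forms the C5–C10 bond and the quaternary C10, and gives malonate anion 12. With C10 quaternary the ketone can enolise only at C2, and this enolate acylates the adjacent malonate ester carbon C3 (Claisen-type 6-exo-trig closure of ring A, C2–C3 bond); the doubly stabilised diketone enolate of 13 is the thermodynamic sink, protonated on work-up. The closest known reaction type is the Michael–Claisen construction of 4-alkoxycarbonylcyclohexane-1,3-diones from δ-keto malonates (the dimedone synthesis), combined with intramolecular enolate additions to alkylidene malonates. The C9 stereocentre controls C10 and C5: allylic 1,3-strain keeps C9–H in the plane of the C10 enolate and the tether folds into a chair with the C11 chain and the malonylidene arm equatorial, so the C10 methyl should end axial and anti to C9–H, and C5–H axial and anti to that methyl (trans fusion); C4 is epimerisable and should settle with the ester equatorial. The step needs C10-over-C2 selectivity in the Michael addition (ring size six against eight), Michael before Claisen (a direct Claisen would need a ten-membered ring) and trans over cis fusion; the last is helped by the reversibility of the Michael step, which lets mismatched adducts revert, and high dilution suppresses intermolecular addition.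

**Step 10**
Reactants: 13 trans-decalin-1,3-dione 4-ester
Product: 14 C3 methyl enol ether (vinylogous ester with C1 ketone)
Conditions: MeOH, HC(OMe)3 (3 equiv), TsOH·H2O (5 mol%), 23 °C
Reagents that add atoms: methanol, CO
Why: Acid-catalysed enol etherification of the cyclic 1,3-diketone (first stage of a Stork–Danheiser sequence) should take place at the C3 carbonyl, the one not flanked by the quaternary C10, as in 4,4-disubstituted cyclohexane-1,3-diones.

**Step 11**
Reactants: 14 C3 methyl enol ether
Product: 16 Δ1-3-keto ester, via C1 allylic alcohol 15 (not isolated)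
Conditions: NaBH4 (2 equiv), CeCl3·7H2O (1.2 equiv), MeOH, 0 °C; then 1 M HCl, THF, 23 °C
Reagents that add atoms: water, O
Why: Luche 1,2-reduction of the vinylogous ester carbonyl (C1), which leaves the methyl ester alone, followed by acid hydrolysis with allylic transposition (Stork–Danheiser) should delete the C1 oxygen and leave the C3 ketone as a Δ1-enone.

**Step 12**
Reactants: 16 Δ1-3-keto ester
Product: 17 C4-methylated enone keto ester
Conditions: K2CO3 (3 equiv), MeI (5 equiv), acetone, 23 °C
Reagents that add atoms: iodomethane, CI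
Why: C-alkylation of the β-keto ester; the axial C10 methyl shields the enolate face syn to it, so MeI should enter anti, giving equatorial C18 and axial CO2Me (C19), the classical outcome for 3-oxo-4-alkoxycarbonyl decalins.

**Step 13**
Reactants: 17 C4-methylated enone keto ester
Product: 18 saturated 3-keto 19-ester
Conditions: [(Ph3P)CuH]6 (0.4 equiv), benzene, H2O (5 equiv), 23 °C
Reagents that add atoms: none
Why: Copper hydride conjugate reduction is selective for the enone and should leave the 1,1-disubstituted C8(17) alkene, the ketone carbonyl and the ester intact.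

**Step 14**
Reactants: 18 saturated 3-keto 19-ester
Product: 19 3,19-diol
Conditions: LiAlH4 (3 equiv), THF, 0 → 23 °C; Fieser work-up
Reagents that add atoms: none
Why: LiAlH4 reduces ester and ketone; axial hydride delivery to C3, from the face away from the axial C19 substituent, should give the equatorial 3-hydroxyl cis to C19.

**Step 15**
Reactants: 19 3,19-diol
Product: 20 3,19-acetonide
Conditions: Me2C(OMe)2, PPTS (cat.), CH2Cl2, 23 °C
Reagents that add atoms: 2,2-dimethoxypropane, COC(C)(C)OC
Why: Transacetalisation of the 1,3-diol gives the six-membered 1,3-dioxane, which protects both hydroxyls through the side-chain chemistry.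

**Step 16**
Reactants: 20 3,19-acetonide
Product: 21 C12 primary alcohol
Conditions: Bu4NF (1.5 equiv), THF, 23 °C
Reagents that add atoms: none
Why: Fluoride cleaves the TIPS ether and leaves the acetonide untouched.

**Step 17**
Reactants: 21 C12 primary alcohol
Product: 22 C12 aldehyde
Conditions: Dess–Martin periodinane, NaHCO3, CH2Cl2, 0 °C
Reagents that add atoms: none
Why: Buffered Dess–Martin oxidation should give the aldehyde without acetonide loss; C9 is not α to the carbonyl and cannot epimerise.

**Step 18**
Reactants: 23 (S)-β-hydroxy-γ-butyrolactone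
Product: 24 (S)-β-(tert-butyldimethylsilyloxy)-γ-butyrolactone
Conditions: TBSCl, imidazole, DMF, 23 °C
Reagents that add atoms: tert-butyldimethylsilyl chloride, CC(C)(C)[Si](C)(C)Cl
Why: Silylation of the secondary alcohol; the stereocentre (future C14) is not touched.

**Step 19**
Reactants: 22 C12 aldehyde; 24 (S)-β-(tert-butyldimethylsilyloxy)-γ-butyrolactone
Product: 25 aldol adduct
Conditions: 24, LDA (1.1 equiv), THF, −78 °C, 30 min; then 22, −78 °C; AcOH quench at −78 °C
Reagents that add atoms: none
Why: Aldol addition of the lithium lactone enolate; the aldehyde should approach anti to the C14 silyloxy group (trans-3,4-disubstituted lactone), the C12 carbinol configuration is inconsequential, and the low temperature suppresses β-elimination of silanolate.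

**Step 20**
Reactants: 25 aldol adduct
Product: 27 14-O-TBS-3,19-O-isopropylideneandrographolide, via C12 mesylate 26 (not isolated)
Conditions: MsCl, Et3N, CH2Cl2, −20 °C; then DBU, 0 °C
Reagents that add atoms: none
Why: Mesylation of the only free hydroxyl and E1cB elimination through the lactone enolate should give the conjugated exocyclic alkene, with the (E) geometry of andrographolide (chain anti to the lactone carbonyl) expected as the favoured isomer.

**Step 21**
Reactants: 27 14-O-TBS-3,19-O-isopropylideneandrographolide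
Product: 28 3,19-O-isopropylideneandrographolide
Conditions: HF·pyridine, pyridine, THF, 0 °C
Reagents that add atoms: none
Why: Buffered HF·pyridine cleaves the secondary TBS ether and should spare the acetonide and the base-sensitive alkylidene lactone.

**Step 22**
Reactants: 28 3,19-O-isopropylideneandrographolide
Product: 29 14-O-acetyl-3,19-O-isopropylideneandrographolide
Conditions: Ac2O, pyridine, DMAP (cat.), CH2Cl2, 0 °C
Reagents that add atoms: acetic anhydride, CC(=O)OC(C)=O
Why: Acylation of the only free hydroxyl under mild, cold conditions, which should avoid SN2′ or elimination chemistry of the allylic acetate.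

**Step 23**
Reactants: 29 14-O-acetyl-3,19-O-isopropylideneandrographolide
Product: 30 14-O-acetylandrographolide (target)
Conditions: AcOH/H2O 7:3, 23 °C
Reagents that add atoms: none
Why: Aqueous acetic acid hydrolyses the acetonide and should leave the allylic acetate, the exocyclic alkene and the C8(17) methylene unchanged.

**Compound list**
1 | 5,5-dimethoxypentan-2-one | CC(=O)CCC(OC)OC | starting material
2 | 5,5-dimethoxypent-1-en-2-yl trifluoromethanesulfonate | C=C(OS(=O)(=O)C(F)(F)F)CCC(OC)OC | intermediate
3 | 2-(5,5-dimethoxypent-1-en-2-yl)-4,4,5,5-tetramethyl-1,3,2-dioxaborolane | C=C(B1OC(C)(C)C(C)(C)O1)CCC(OC)OC | intermediate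
4 | 5,6-dihydro-2H-pyran-2-one | O=C1C=CCCO1 | starting material
5 | (4S)-4-(5,5-dimethoxypent-1-en-2-yl)oxan-2-one | O=C1C[C@@H](C(=C)CCC(OC)OC)CCO1 | intermediate
6 | (3R,4S)-4-(5,5-dimethoxypent-1-en-2-yl)-3-methyloxan-2-one (trans) | O=C1[C@H](C)[C@@H](C(=C)CCC(OC)OC)CCO1 | intermediate
7 | (3R,4S)-4-(2-hydroxyethyl)-8,8-dimethoxy-3-methyl-5-methylideneoctan-2-one | CC(=O)[C@H](C)[C@@H](C(=C)CCC(OC)OC)CCO | intermediate
8 | (3R,4S)-8,8-dimethoxy-3-methyl-5-methylidene-4-[2-(triisopropylsilyloxy)ethyl]octan-2-one | CC(=O)[C@H](C)[C@@H](C(=C)CCC(OC)OC)CCO[Si](C(C)C)(C(C)C)C(C)C | intermediate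
9 | (5S,6R)-6-methyl-4-methylidene-7-oxo-5-[2-(triisopropylsilyloxy)ethyl]octanal | CC(=O)[C@H](C)[C@@H](C(=C)CCC=O)CCO[Si](C(C)C)(C(C)C)C(C)C | intermediate
10 | dimethyl malonate | COC(=O)CC(=O)OC | starting material
11 | dimethyl 2-[(5S,6R)-6-methyl-4-methylidene-7-oxo-5-[2-(triisopropylsilyloxy)ethyl]octylidene]propanedioate | CC(=O)[C@H](C)[C@@H](C(=C)CCC=C(C(=O)OC)C(=O)OC)CCO[Si](C(C)C)(C(C)C)C(C)C | intermediate
12 | dimethyl 2-[(1R,2R,3R)-2-acetyl-2-methyl-4-methylidene-3-[2-(triisopropylsilyloxy)ethyl]cyclohexyl]propanedioate | C=C1CC[C@H](C(C(=O)OC)C(=O)OC)[C@@](C)(C(C)=O)[C@@H]1CCO[Si](C(C)C)(C(C)C)C(C)C | intermediate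
13 | methyl (4R,5R,9R,10R)-10-methyl-8-methylidene-1,3-dioxo-9-[2-(triisopropylsilyloxy)ethyl]decalin-4-carboxylate (labdane numbering; trans-fused; diketo tautomer shown; C4 epimerisable) | C=C1CC[C@@H]2[C@@H](C(=O)OC)C(=O)CC(=O)[C@@]2(C)[C@@H]1CCO[Si](C(C)C)(C(C)C)C(C)C | intermediate
14 | methyl (4R,5R,9R,10R)-3-methoxy-10-methyl-8-methylidene-1-oxo-9-[2-(triisopropylsilyloxy)ethyl]decal-2-ene-4-carboxylate (C4 epimerisable) | C=C1CC[C@@H]2[C@@H](C(=O)OC)C(OC)=CC(=O)[C@@]2(C)[C@@H]1CCO[Si](C(C)C)(C(C)C)C(C)C | intermediate
15 | methyl (4R,5R,9R,10R)-1-hydroxy-3-methoxy-10-methyl-8-methylidene-9-[2-(triisopropylsilyloxy)ethyl]decal-2-ene-4-carboxylate (C1 epimers) | C=C1CC[C@@H]2[C@@H](C(=O)OC)C(OC)=CC(O)[C@@]2(C)[C@@H]1CCO[Si](C(C)C)(C(C)C)C(C)C | intermediate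
16 | methyl (4R,5R,9R,10R)-10-methyl-8-methylidene-3-oxo-9-[2-(triisopropylsilyloxy)ethyl]decal-1-ene-4-carboxylate (C4 epimerisable) | C=C1CC[C@@H]2[C@@H](C(=O)OC)C(=O)C=C[C@@]2(C)[C@@H]1CCO[Si](C(C)C)(C(C)C)C(C)C | intermediate
17 | methyl (4S,5S,9R,10S)-4,10-dimethyl-8-methylidene-3-oxo-9-[2-(triisopropylsilyloxy)ethyl]decal-1-ene-4-carboxylate (ester axial, cis to the C10 methyl) | C=C1CC[C@@H]2[C@](C)(C(=O)OC)C(=O)C=C[C@@]2(C)[C@@H]1CCO[Si](C(C)C)(C(C)C)C(C)C | intermediate
18 | methyl (4S,5S,9R,10S)-4,10-dimethyl-8-methylidene-3-oxo-9-[2-(triisopropylsilyloxy)ethyl]decalin-4-carboxylate | C=C1CC[C@@H]2[C@](C)(C(=O)OC)C(=O)CC[C@@]2(C)[C@@H]1CCO[Si](C(C)C)(C(C)C)C(C)C | intermediate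
19 | (3R,4R,5S,9R,10S)-4-(hydroxymethyl)-4,10-dimethyl-8-methylidene-9-[2-(triisopropylsilyloxy)ethyl]decalin-3-ol | C=C1CC[C@@H]2[C@](C)(CO)[C@H](O)CC[C@@]2(C)[C@@H]1CCO[Si](C(C)C)(C(C)C)C(C)C | intermediate
20 | 3,19-acetonide (2,2-dimethyl-1,3-dioxane across O3 and O19) of 19 | C=C1CC[C@@H]2[C@]3(C)COC(C)(C)O[C@@H]3CC[C@@]2(C)[C@@H]1CCO[Si](C(C)C)(C(C)C)C(C)C | intermediate
21 | (3R,4R,5S,9R,10S)-3,19-O-isopropylidene-13,14,15,16-tetranorlabd-8(17)-ene-3,12,19-triol (free C12 hydroxyl) | C=C1CC[C@@H]2[C@]3(C)COC(C)(C)O[C@@H]3CC[C@@]2(C)[C@@H]1CCO | intermediate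
22 | (3R,4R,5S,9R,10S)-3,19-isopropylidenedioxy-13,14,15,16-tetranorlabd-8(17)-en-12-al | C=C1CC[C@@H]2[C@]3(C)COC(C)(C)O[C@@H]3CC[C@@]2(C)[C@@H]1CC=O | intermediate
23 | (S)-4-hydroxyoxolan-2-one ((S)-β-hydroxy-γ-butyrolactone) | C1C(=O)OC[C@H]1O | starting material
24 | (S)-4-(tert-butyldimethylsilyloxy)oxolan-2-one | C1C(=O)OC[C@H]1O[Si](C)(C)C(C)(C)C | intermediate
25 | aldol adduct: (13S,14S)-14-O-TBS-12-hydroxy-12,13-dihydro-3,19-O-isopropylideneandrographolide (trans lactone, C12 epimers) | C=C1CC[C@@H]2[C@]3(C)COC(C)(C)O[C@@H]3CC[C@@]2(C)[C@@H]1CC(O)[C@@H]1C(=O)OC[C@H]1O[Si](C)(C)C(C)(C)C | intermediate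
26 | C12 methanesulfonate of 25 | C=C1CC[C@@H]2[C@]3(C)COC(C)(C)O[C@@H]3CC[C@@]2(C)[C@@H]1CC(OS(C)(=O)=O)[C@@H]1C(=O)OC[C@H]1O[Si](C)(C)C(C)(C)C | intermediate
27 | (12E,14S)-14-O-(tert-butyldimethylsilyl)-3,19-O-isopropylideneandrographolide | C=C1CC[C@@H]2[C@]3(C)COC(C)(C)O[C@@H]3CC[C@@]2(C)[C@@H]1C/C=C1/C(=O)OC[C@H]1O[Si](C)(C)C(C)(C)C | intermediate
28 | 3,19-O-isopropylideneandrographolide | C=C1CC[C@@H]2[C@]3(C)COC(C)(C)O[C@@H]3CC[C@@]2(C)[C@@H]1C/C=C1/C(=O)OC[C@H]1O | intermediate
29 | 14-O-acetyl-3,19-O-isopropylideneandrographolide | C=C1CC[C@@H]2[C@]3(C)COC(C)(C)O[C@@H]3CC[C@@]2(C)[C@@H]1C/C=C1/C(=O)OC[C@H]1OC(C)=O | intermediate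
30 | 14-O-acetylandrographolide, (3R,4R,5S,9R,10S,12E,14S) | C=C1CC[C@@H]2[C@](C)(CO)[C@H](O)CC[C@@]2(C)[C@@H]1C/C=C1/C(=O)OC[C@H]1OC(C)=O | target

**Step count and risks**
Total steps: 23 (22 on the main line plus the silylation of 23 in step 18).
Longest linear sequence: 22 steps (1 to 30 through steps 1–17 and 19–23).

The three steps most likely to fail:

1. Step 9. Facial control at C10 may erode during the reversible Michael addition (cis-fused or C9/C10-mismatched material), or the cascade may stall at the malonate anion with deconjugation of the alkylidene malonate. Fallback, from 11: equilibrating silylation (TMSCl, Et3N, DMF, 80 °C) gives the more substituted trimethylsilyl enol ether F1. TiCl4 in CH2Cl2 at −78 °C then effects an intramolecular Mukaiyama–Michael addition under kinetic, chair-controlled conditions to give 12, now isolated. NaOMe in MeOH closes ring A in a separate operation, and the route is rejoined at 13.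

2. Step 10. Regiocontrol in the enol ether formation may be poor, with methanol entering at the C1 carbonyl; the Luche reduction of the hindered C1 carbonyl in step 11 may also be incomplete. Fallback, from 13: the regioisomer is used rather than discarded. The C1-methoxy enone F2 is reduced at its C3 ketone under Luche conditions to the equatorial allylic alcohol F3. Buffered hydrolysis (oxalic acid on wet silica) gives the 3-hydroxy-1-ketone F4. Its tosylhydrazone F5 (TsNHNH2, MeOH) is reduced with catecholborane and NaOAc to the β-hydroxy ester F6, in which C1 is a methylene group. Fráter–Seebach methylation of the dianion (LDA, 2.2 equiv; MeI) gives the C4-methylated hydroxy ester F7, the methyl entering anti to the alkoxide and to the C10 methyl. LiAlH4 then gives the diol, and the route is rejoined at 19.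

3. Step 19. Silanolate may be lost by β-elimination from the lithium enolate of 24 before or after the addition, and double-bond geometry may erode in the E1cB step that follows. Fallback, from 22: the dianion of unprotected 23 (LDA, 2.2 equiv, THF, −78 °C), whose C14 alkoxide cannot leave, adds to 22 to give the aldol diol F8. Ac2O, pyridine and DMAP give the 12,14-diacetate F9. DBU at 0 °C should then remove only the exocyclic C12 acetate, because C13–H is cis to the C14 acetate and only the C12 acetate can align anti-periplanar to it. The route is rejoined at 29, and steps 20–22 are not needed.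

**Further compounds**
F1 | step 9 | tetrasubstituted trimethylsilyl enol ether of 11 (C10=C1, E/Z mixture) | CC(O[Si](C)(C)C)=C(C)[C@@H](C(=C)CCC=C(C(=O)OC)C(=O)OC)CCO[Si](C(C)C)(C(C)C)C(C)C
F2 | step 10 | C1-methoxy enone, regioisomer of 14 (C1 enol ether, C3 ketone) | C=C1CC[C@@H]2[C@@H](C(=O)OC)C(=O)C=C(OC)[C@@]2(C)[C@@H]1CCO[Si](C(C)C)(C(C)C)C(C)C
F3 | step 10 | C3 equatorial allylic alcohol of F2 | C=C1CC[C@@H]2[C@@H](C(=O)OC)[C@H](O)C=C(OC)[C@@]2(C)[C@@H]1CCO[Si](C(C)C)(C(C)C)C(C)C
F4 | step 10 | 3-hydroxy-1-ketone (ketol) | C=C1CC[C@@H]2[C@@H](C(=O)OC)[C@H](O)CC(=O)[C@@]2(C)[C@@H]1CCO[Si](C(C)C)(C(C)C)C(C)C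
F5 | step 10 | C1 tosylhydrazone of F4 | C=C1CC[C@@H]2[C@@H](C(=O)OC)[C@H](O)CC(=NNS(=O)(=O)c3ccc(C)cc3)[C@@]2(C)[C@@H]1CCO[Si](C(C)C)(C(C)C)C(C)C
F6 | step 10 | 3-hydroxy 19-ester with C1 methylene | C=C1CC[C@@H]2[C@@H](C(=O)OC)[C@H](O)CC[C@@]2(C)[C@@H]1CCO[Si](C(C)C)(C(C)C)C(C)C
F7 | step 10 | C4-methylated 3-hydroxy 19-ester | C=C1CC[C@@H]2[C@](C)(C(=O)OC)[C@H](O)CC[C@@]2(C)[C@@H]1CCO[Si](C(C)C)(C(C)C)C(C)C
F8 | step 19 | aldol diol (12,14-dihydroxy, trans lactone, C12 epimers) | C=C1CC[C@@H]2[C@]3(C)COC(C)(C)O[C@@H]3CC[C@@]2(C)[C@@H]1CC(O)[C@@H]1C(=O)OC[C@H]1O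
F9 | step 19 | 12,14-diacetate of F8 | C=C1CC[C@@H]2[C@]3(C)COC(C)(C)O[C@@H]3CC[C@@]2(C)[C@@H]1CC(OC(C)=O)[C@@H]1C(=O)OC[C@H]1OC(C)=O
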